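**Retrosynthetic overview**
- The two formyl groups come last (double Vilsmeier–Haack on the free diphenol). Before that: benzyl ethers off, sulfonyl group off the cyclopropane, and the CMe2 bridge put on a ring vinyl sulfone by a sulfonium-ylide Michael/ring-closure.
- Key disconnection: a retro-[4+2] opens the cyclohexene and the cyclopentane together, cutting the ring CH2–CH(CH3) bond and the bond between the aryloxy quaternary carbon and the ring-fusion CH. This leads back to an eight-membered benzoxocine carrying a (Z)-aryl enol ether and a 2-sulfonyl-1,3-diene.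
- Enabling feature: in the six-membered carbocycle the aryl-ether carbon is directly bonded to the CH(CH3), so this C–C pair is an enol ether of the phloroglucinol oxygen. The ring CH2, the two cyclopropane CH carbons and the ring-fusion CH are a four-carbon diene whose central C=C is left exactly where the cyclopropane is built, and the quaternary C–CH3 carbon holds both tethers.
- The enol ether comes from an eight-membered aryl lactone (Takai–Utimoto ethylidenation), the lactone from a seco acid. The quaternary carbon and the benzylic CH(isobutyl) centre are set on a dihydrocoumarin (asymmetric conjugate addition, then two enolate reactions).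
- Ring order: chromanone (temporary) → benzoxocinone → cyclohexene + cyclopentane + oxepane bridge (key step) → cyclopropane.

Key step: step 11

Remark (assumption): isopropyldiphenylsulfonium tetrafluoroborate and the ferrocenyl diphosphine are taken as catalogue reagents, and the ligand enantiomer is the one that gives the 4R lactone in step 2.

Step 1
Reactants: 1 5,7-dihydroxy-2H-chromen-2-one
Product: 2 5,7-bis(benzyloxy)-2H-chromen-2-one
Conditions: BnBr (2.3 equiv), K2CO3, DMF, 60 °C
Reagents that add atoms: benzyl bromide BrCc1ccccc1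
Why: Williamson O-benzylation masks both phenols as ethers that should survive all later base, hydride, organometal and Lewis-acid steps and fall together under neutral hydrogenolysis.

Step 2
Reactants: 2 5,7-bis(benzyloxy)-2H-chromen-2-one; 3 isobutylmagnesium bromide
Product: 4 (4R)-5,7-bis(benzyloxy)-4-(2-methylpropyl)chroman-2-one
Conditions: CuBr·SMe2 (5 mol %), 1-[2-(diphenylphosphino)ferrocenyl]ethyldicyclohexylphosphine (6 mol %), tBuOMe, −72 °C; then 1 M HCl
Reagents that add atoms: none
Why: Copper-catalysed asymmetric conjugate addition of a Grignard reagent to a coumarin, in which the chiral diphosphine–copper complex selects the face of the enoate and so sets the benzylic stereocentre.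

Step 3
Reactants: 4 (4R)-5,7-bis(benzyloxy)-4-(2-methylpropyl)chroman-2-one
Product: 5 (3R,4R)-5,7-bis(benzyloxy)-3-methyl-4-(2-methylpropyl)chroman-2-one
Conditions: LiN(SiMe3)2, THF, −78 °C; MeI
Reagents that add atoms: iodomethane CI
Why: Lactone enolate alkylation, with methyl entering trans to the 4-isobutyl group; this centre is flattened again in step 4, so only its constitution matters.

Step 4
Reactants: 5 (3R,4R)-5,7-bis(benzyloxy)-3-methyl-4-(2-methylpropyl)chroman-2-one; 6 tert-butyl acrylate
Product: 7 tert-butyl 3-[(3R,4S)-5,7-bis(benzyloxy)-3-methyl-4-(2-methylpropyl)-2-oxochroman-3-yl]propanoate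
Conditions: LiN(SiMe3)2, THF, −78 °C; 6, −78 → −40 °C; AcOH
Reagents that add atoms: none
Why: Michael addition of the tetrasubstituted lactone enolate to the acrylate; the 4-isobutyl group, held pseudo-axial by the peri benzyloxy group, blocks one face, so the chain enters trans to it and the quaternary centre forms with methyl cis to isobutyl.

Step 5
Reactants: 7 tert-butyl 3-[(3R,4S)-5,7-bis(benzyloxy)-3-methyl-4-(2-methylpropyl)-2-oxochroman-3-yl]propanoate
Product: 8 tert-butyl 3-[(3R,4S)-5,7-bis(benzyloxy)-2-hydroxy-3-methyl-4-(2-methylpropyl)chroman-3-yl]propanoate (both C2 epimers)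
Conditions: iBu2AlH (1.2 equiv), CH2Cl2, −78 °C; aq. KNaC4H4O6
Reagents that add atoms: none
Why: Low-temperature hydride reduction should stop at the lactol because the tetrahedral aluminate is stable, and the electrophilic aryl lactone should react ahead of the hindered tert-butyl ester.

Step 6
Reactants: 8 tert-butyl 3-[(3R,4S)-5,7-bis(benzyloxy)-2-hydroxy-3-methyl-4-(2-methylpropyl)chroman-3-yl]propanoate
Product: 9 tert-butyl (4R,5E)-4-[(1R)-1-[2,4-bis(benzyloxy)-6-hydroxyphenyl]-3-methylbutyl]-6-iodo-4-methylhex-5-enoate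
Conditions: CrCl2 (8 equiv), CHI3 (3 equiv), THF, 0 → 25 °C
Reagents that add atoms: iodoform IC(I)I
Why: Takai iodo-olefination of the hydroxy-aldehyde tautomer of the lactol, which should give the E alkenyl iodide from a hindered aldehyde and at the same time free the phenol needed for the later ring.

Step 7
Reactants: 9 tert-butyl (4R,5E)-4-[(1R)-1-[2,4-bis(benzyloxy)-6-hydroxyphenyl]-3-methylbutyl]-6-iodo-4-methylhex-5-enoate
Product: 10 (4R,5E)-4-[(1R)-1-[2,4-bis(benzyloxy)-6-hydroxyphenyl]-3-methylbutyl]-6-iodo-4-methylhex-5-enoic acid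
Conditions: Me3SiOTf, 2,6-lutidine, CH2Cl2, 0 °C; then MeOH, aq. citric acid
Reagents that add atoms: none
Why: Silyl-triflate cleavage of the tert-butyl ester with loss of 2-methylpropene under buffered conditions, chosen so that the electron-rich arene is not tert-butylated as it could be in strong protic acid.

Step 8
Reactants: 10 (4R,5E)-4-[(1R)-1-[2,4-bis(benzyloxy)-6-hydroxyphenyl]-3-methylbutyl]-6-iodo-4-methylhex-5-enoic acid
Product: 11 (5R,6R)-7,9-bis(benzyloxy)-5-[(E)-2-iodoethenyl]-5-methyl-6-(2-methylpropyl)-3,4,5,6-tetrahydro-2H-1-benzoxocin-2-one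
Conditions: 2-methyl-6-nitrobenzoic anhydride, DMAP, CH2Cl2 (2 mM, slow addition), 25 °C
Reagents that add atoms: none
Why: Shiina lactonisation (mixed anhydride, acyl transfer by DMAP) at high dilution, in which the quaternary carbon and the ortho-phenylene unit should preorganise the eight-membered ring.

Step 9
Reactants: 11 (5R,6R)-7,9-bis(benzyloxy)-5-[(E)-2-iodoethenyl]-5-methyl-6-(2-methylpropyl)-3,4,5,6-tetrahydro-2H-1-benzoxocin-2-one
Product: 12 (2Z,5R,6R)-7,9-bis(benzyloxy)-2-ethylidene-5-[(E)-2-iodoethenyl]-5-methyl-6-(2-methylpropyl)-3,4,5,6-tetrahydro-2H-1-benzoxocine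
Conditions: CH3CHBr2, TiCl4, TMEDA, Zn, PbCl2 (cat.), THF, 0 → 25 °C; aq. K2CO3
Reagents that add atoms: 1,1-dibromoethane CC(Br)Br
Why: Takai–Utimoto alkylidenation of an ester carbonyl should give the Z enol ether (methyl cis to oxygen); it is run before any terminal alkene exists because the titanium alkylidene can engage such alkenes, whereas the hindered E alkenyl iodide should be inert.

Step 10
Reactants: 13 phenyl vinyl sulfone
Product: 14 tributyl[1-(phenylsulfonyl)ethenyl]stannane
Conditions: LiN(iPr)2, THF, −95 °C; Bu3SnCl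
Reagents that add atoms: tributyltin chloride CCCC[Sn](Cl)(CCCC)CCCC
Why: The vinylic hydrogen alpha to the sulfonyl group is acidic enough for low-temperature lithiation, and the alkenyllithium is trapped on tin before it can add to unreacted sulfone.

Step 11
Reactants: 12 (2Z,5R,6R)-7,9-bis(benzyloxy)-2-ethylidene-5-[(E)-2-iodoethenyl]-5-methyl-6-(2-methylpropyl)-3,4,5,6-tetrahydro-2H-1-benzoxocine; 14 tributyl[1-(phenylsulfonyl)ethenyl]stannane
Product: 16 pentacyclic vinyl sulfone (Diels–Alder adduct; cyclohexene C=C between the two future cyclopropane carbons with PhSO2 on the one bonded to the ring CH2), via sulfonyl diene 15 (not isolated)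
Conditions: Pd(PPh3)4 (5 mol %), CuI (10 mol %), CsF (2 equiv), DMF, 45 °C; then 110 °C
Reagents that add atoms: none
Why: A Stille coupling (oxidative addition of zerovalent palladium into the alkenyl carbon–iodine bond, copper-assisted tin-to-palladium transfer, reductive elimination with retention) gives the E 2-sulfonyl-1,3-diene 15, which on warming should undergo an intramolecular Diels–Alder reaction of inverse electron demand in which the nucleophilic CH of the Z aryl enol ether bonds to the CH2 terminus of the diene (beta to sulfur) while the aryloxy carbon bonds to the other terminus, concerted but asynchronous. The closest known reactions are the [4+2] cycloadditions of 2-(arylsulfonyl)-1,3-dienes with enol ethers and the intramolecular Diels–Alder reaction of 1,3,8-nonatrienes, here run across an eight-membered ring. The cyclohexene is closed by the [4+2] itself, and the same new bond from the aryloxy carbon to the diene terminus closes the cyclopentane over the three-carbon tether and divides the benzoxocine so that the seven-membered oxa-bridge appears. The aryloxy quaternary centre is fixed because the aryl–CH(isobutyl) strap can span the new cyclopentane on one face only, the ring-fusion CH follows because the diene can reach the enol ether CH only from the opposite face (cis fusion, hydrogen cis to oxygen), and the CH(CH3) centre follows from suprafacial addition to the Z enol ether (methyl cis to oxygen). The step needs cyclisation to outrun diene dimerisation and the Z geometry to stay intact: the strap holds the two pi systems 1,4 across the ring, the sulfonyl group lowers the diene LUMO and favours the s-cis form, and the basic fluoride medium keeps the enol ether from acid-induced isomerisation.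

Step 12
Reactants: 16 pentacyclic vinyl sulfone
Product: 17 cyclopropyl sulfone (gem-dimethylcyclopropane fused cis to the cyclohexane; PhSO2 on the cyclopropane carbon bonded to the ring CH2)
Conditions: [Ph2S–CHMe2]BF4, LiN(iPr)2, DME, −78 °C; then 16, −78 → −20 °C
Reagents that add atoms: isopropyldiphenylsulfonium tetrafluoroborate CC(C)[S+](c1ccccc1)c1ccccc1.F[B-](F)(F)F
Why: Michael-initiated ring closure by sulfonium-ylide isopropylidene transfer: the ylide carbon should add to the beta carbon of the vinyl sulfone on the convex face (the side of the ring-fusion hydrogen, away from the cyclopentane CH2 that stands axial 1,3 to it), and the alpha-sulfonyl carbanion then displaces Ph2S, so both new cyclopropane bonds lie on that face.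

Step 13
Reactants: 17 cyclopropyl sulfone
Product: 18 bis(benzyl ether) of the 3,5-di-deformyl target
Conditions: Na/Hg (6 wt % Na), Na2HPO4, MeOH–THF, −20 → 20 °C
Reagents that add atoms: none
Why: Reductive desulfonylation by electron transfer; the cyclopropyl radical or anion cannot invert because the ring fusion must stay cis, so hydrogen replaces sulfur with retention.

Step 14
Reactants: 18 bis(benzyl ether) of the 3,5-di-deformyl target
Product: 19 3,5-di-deformyl target (diphenol)
Conditions: H2 (1 atm), palladium on carbon (Pd/C, 10 wt %), EtOAc–EtOH, 25 °C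
Reagents that add atoms: none
Why: Neutral hydrogenolysis of the two benzyl aryl ethers, which should leave the unactivated gem-dimethylcyclopropane and the tertiary alkyl aryl ether untouched.

Step 15
Reactants: 19 3,5-di-deformyl target (diphenol)
Product: 20 CNP0202714.1 (target)
Conditions: POCl3, DMF, MeCN, 0 → 25 °C; then H2O, 50 °C
Reagents that add atoms: N,N-dimethylformamide CN(C)C=O; water O
Why: Twofold Vilsmeier–Haack formylation at the two free positions of the phloroglucinol-type ring, each flanked by two oxygens, followed by hydrolysis of the bis-iminium salt to the dialdehyde.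

**Compound list**
1 | 5,7-dihydroxy-2H-chromen-2-one | O=c1ccc2c(O)cc(O)cc2o1 | starting material
2 | 5,7-bis(benzyloxy)-2H-chromen-2-one | O=c1ccc2c(OCc3ccccc3)cc(OCc3ccccc3)cc2o1 | intermediate
3 | isobutylmagnesium bromide | CC(C)C[Mg]Br | starting material
4 | (4R)-5,7-bis(benzyloxy)-4-(2-methylpropyl)chroman-2-one | CC(C)C[C@H]1c2c(OCc3ccccc3)cc(OCc3ccccc3)cc2OC(=O)C1 | intermediate
5 | (3R,4R)-5,7-bis(benzyloxy)-3-methyl-4-(2-methylpropyl)chroman-2-one (methyl trans to isobutyl) | CC(C)C[C@H]1c2c(OCc3ccccc3)cc(OCc3ccccc3)cc2OC(=O)[C@@H]1C | intermediate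
6 | tert-butyl acrylate | C=CC(=O)OC(C)(C)C | starting material
7 | tert-butyl 3-[(3R,4S)-5,7-bis(benzyloxy)-3-methyl-4-(2-methylpropyl)-2-oxochroman-3-yl]propanoate (methyl cis to isobutyl) | CC(C)C[C@H]1c2c(OCc3ccccc3)cc(OCc3ccccc3)cc2OC(=O)[C@]1(C)CCC(=O)OC(C)(C)C | intermediate
8 | tert-butyl 3-[(3R,4S)-5,7-bis(benzyloxy)-2-hydroxy-3-methyl-4-(2-methylpropyl)chroman-3-yl]propanoate (lactol, both C2 epimers) | CC(C)C[C@H]1c2c(OCc3ccccc3)cc(OCc3ccccc3)cc2OC(O)[C@]1(C)CCC(=O)OC(C)(C)C | intermediate
9 | tert-butyl (4R,5E)-4-[(1R)-1-[2,4-bis(benzyloxy)-6-hydroxyphenyl]-3-methylbutyl]-6-iodo-4-methylhex-5-enoate | CC(C)C[C@@H](c1c(OCc2ccccc2)cc(OCc2ccccc2)cc1O)[C@@](C)(CCC(=O)OC(C)(C)C)/C=C/I | intermediate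
10 | (4R,5E)-4-[(1R)-1-[2,4-bis(benzyloxy)-6-hydroxyphenyl]-3-methylbutyl]-6-iodo-4-methylhex-5-enoic acid | CC(C)C[C@@H](c1c(OCc2ccccc2)cc(OCc2ccccc2)cc1O)[C@@](C)(CCC(O)=O)/C=C/I | intermediate
11 | (5R,6R)-7,9-bis(benzyloxy)-5-[(E)-2-iodoethenyl]-5-methyl-6-(2-methylpropyl)-3,4,5,6-tetrahydro-2H-1-benzoxocin-2-one | CC(C)C[C@H]1c2c(OCc3ccccc3)cc(OCc3ccccc3)cc2OC(=O)CC[C@@]1(C)/C=C/I | intermediate
12 | (2Z,5R,6R)-7,9-bis(benzyloxy)-2-ethylidene-5-[(E)-2-iodoethenyl]-5-methyl-6-(2-methylpropyl)-3,4,5,6-tetrahydro-2H-1-benzoxocine | CC(C)C[C@H]1c2c(OCc3ccccc3)cc(OCc3ccccc3)cc2O/C(=C\C)CC[C@@]1(C)/C=C/I | intermediate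
13 | phenyl vinyl sulfone | C=CS(=O)(=O)c1ccccc1 | starting material
14 | tributyl[1-(phenylsulfonyl)ethenyl]stannane | C=C([Sn](CCCC)(CCCC)CCCC)S(=O)(=O)c1ccccc1 | intermediate
15 | (2Z)-7,9-bis(benzyloxy)-2-ethylidene-5-methyl-6-(2-methylpropyl)-5-[(1E)-3-(phenylsulfonyl)buta-1,3-dienyl]-3,4,5,6-tetrahydro-2H-1-benzoxocine (C5 and C6 as in 12) | CC(C)C[C@H]1c2c(OCc3ccccc3)cc(OCc3ccccc3)cc2O/C(=C\C)CC[C@@]1(C)/C=C/C(=C)S(=O)(=O)c1ccccc1 | intermediate
16 | pentacyclic vinyl sulfone: cis-fused cyclopentane/cyclohexene bridged by the aryl ether; ring-fusion H, ether O and secondary methyl all cis; PhSO2 on the alkene carbon next to the ring CH2 | CC(C)C[C@H]1c2c(OCc4ccccc4)cc(OCc4ccccc4)cc2O[C@]23CC[C@@]1(C)[C@H]2C=C(S(=O)(=O)c4ccccc4)C[C@@H]3C | intermediate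
17 | cyclopropyl sulfone: as 18 with PhSO2 in place of H on the cyclopropane carbon bonded to the ring CH2 | CC(C)C[C@H]1c2c(OCc4ccccc4)cc(OCc4ccccc4)cc2O[C@]23CC[C@@]1(C)[C@H]2[C@H]1[C@@](S(=O)(=O)c4ccccc4)(C[C@@H]3C)C1(C)C | intermediate
18 | bis(benzyl ether) of the 3,5-di-deformyl target | CC(C)C[C@H]1c2c(OCc4ccccc4)cc(OCc4ccccc4)cc2O[C@]23CC[C@@]1(C)[C@H]2[C@H]1[C@@H](C[C@@H]3C)C1(C)C | intermediate
19 | 3,5-di-deformyl target (diphenol) | CC(C)C[C@H]1c2c(O)cc(O)cc2O[C@]23CC[C@@]1(C)[C@H]2[C@H]1[C@@H](C[C@@H]3C)C1(C)C | intermediate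
20 | CNP0202714.1 | CC(C)C[C@H]1c2c(O)c(C=O)c(O)c(C=O)c2O[C@]23CC[C@@]1(C)[C@H]2[C@H]1[C@@H](C[C@@H]3C)C1(C)C | target

Total step count: 15. Longest linear sequence: 14 steps (steps 1–9 and 11–15; step 10 is a one-step side branch).

**Steps most likely to fail**

Step 11. The alkenylstannane may transfer slowly and lose tin by protonation, or the electron-poor diene may oligomerise before it cyclises. The fallback gives up the sulfonyl activation. It sets out from 12: Stille coupling with tributyl(vinyl)stannane (Pd(PPh3)4, CuI, CsF, DMF, 45 °C) gives the unactivated E diene F1. A thermal intramolecular Diels–Alder reaction (toluene, BHT, 190 °C, sealed tube) then gives the cyclohexene F2, under the same geometric control. Dibromocarbene addition (CHBr3, KOtBu, pentane, 0 °C) gives the dibromocyclopropane F3; convex-face addition is hoped for here but is less secure than in step 12, because the axial secondary methyl lies on that face. Exchange of both bromines for methyl (Me2CuLi, Et2O, −20 °C; then MeI) comes back to the route at 18.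

Step 12. The tertiary ylide may add too slowly to the hindered beta carbon, and the base may instead remove the gamma hydrogen and shift the double bond to the allyl sulfone. The fallback uses a small, non-basic dipole. It sets out from 16: 1,3-dipolar cycloaddition of 2-diazopropane (made from acetone hydrazone with Ag2O; Et2O, −30 °C) should give the 1-pyrazoline F4, with the carbon terminus on the beta carbon and approach from the same convex face. Photolysis (350 nm, benzene) with loss of nitrogen comes back to the route at 17.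

Step 8. Intermolecular esterification to dimers and oligomers may outrun closure of the eight-membered ring. The fallback closes the ring by metathesis at the CH2–CH2 bond instead of at the ester bond. It sets out from 5: Michael addition of its enolate to phenyl vinyl sulfoxide (LiN(SiMe3)2, THF, −78 °C) gives the sulfoxide F5, and thermal sulfoxide elimination (toluene, 110 °C) gives the 3-vinyl lactone F6. Reduction with iBu2AlH (−78 °C) gives the lactol F7, and Takai iodo-olefination (CrCl2, CHI3) gives the phenol F8. Acylation with acryloyl chloride (Et3N, CH2Cl2, 0 °C) gives the aryl acrylate F9. Ring-closing metathesis with the second-generation Grubbs catalyst, [1,3-bis(2,4,6-trimethylphenyl)imidazolidin-2-ylidene]dichloro(benzylidene)(tricyclohexylphosphine)ruthenium (CH2Cl2, 1 mM, 40 °C), gives the unsaturated eight-membered lactone F10. Conjugate reduction with [(Ph3P)CuH]6 (toluene, 25 °C) comes back to the route at 11.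

**Further compounds**
F1 | step 11 | (2Z)-7,9-bis(benzyloxy)-5-[(1E)-buta-1,3-dienyl]-2-ethylidene-5-methyl-6-(2-methylpropyl)-3,4,5,6-tetrahydro-2H-1-benzoxocine | CC(C)C[C@H]1c2c(OCc3ccccc3)cc(OCc3ccccc3)cc2O/C(=C\C)CC[C@@]1(C)/C=C/C=C
F2 | step 11 | pentacyclic cyclohexene without sulfonyl group (Diels–Alder adduct of F1) | CC(C)C[C@H]1c2c(OCc4ccccc4)cc(OCc4ccccc4)cc2O[C@]23CC[C@@]1(C)[C@H]2C=CC[C@@H]3C
F3 | step 11 | gem-dibromocyclopropane analogue of 18 | CC(C)C[C@H]1c2c(OCc4ccccc4)cc(OCc4ccccc4)cc2O[C@]23CC[C@@]1(C)[C@H]2[C@H]1[C@@H](C[C@@H]3C)C1(Br)Br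
F4 | step 12 | 1-pyrazoline from 16 and 2-diazopropane (CMe2 on the former beta carbon; N on the sulfonyl carbon) | CC(C)C[C@H]1c2c(OCc4ccccc4)cc(OCc4ccccc4)cc2O[C@]23CC[C@@]1(C)[C@H]2[C@H]1[C@@](S(=O)(=O)c4ccccc4)(C[C@@H]3C)N=NC1(C)C
F5 | step 8 | 5,7-bis(benzyloxy)-3-methyl-4-(2-methylpropyl)-3-[2-(phenylsulfinyl)ethyl]chroman-2-one (methyl cis to isobutyl; sulfoxide epimers) | CC(C)C[C@H]1c2c(OCc3ccccc3)cc(OCc3ccccc3)cc2OC(=O)[C@]1(C)CCS(=O)c1ccccc1
F6 | step 8 | 5,7-bis(benzyloxy)-3-ethenyl-3-methyl-4-(2-methylpropyl)chroman-2-one (methyl cis to isobutyl) | CC(C)C[C@H]1c2c(OCc3ccccc3)cc(OCc3ccccc3)cc2OC(=O)[C@]1(C)C=C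
F7 | step 8 | 5,7-bis(benzyloxy)-3-ethenyl-3-methyl-4-(2-methylpropyl)chroman-2-ol (both C2 epimers) | CC(C)C[C@H]1c2c(OCc3ccccc3)cc(OCc3ccccc3)cc2OC(O)[C@]1(C)C=C
F8 | step 8 | 3,5-bis(benzyloxy)-2-[(1E)-3-ethenyl-1-iodo-3,6-dimethylhept-1-en-4-yl]phenol | CC(C)C[C@@H](c1c(OCc2ccccc2)cc(OCc2ccccc2)cc1O)[C@@](C)(C=C)/C=C/I
F9 | step 8 | acrylate ester of phenol F8 | CC(C)C[C@@H](c1c(OCc2ccccc2)cc(OCc2ccccc2)cc1OC(=O)C=C)[C@@](C)(C=C)/C=C/I
F10 | step 8 | (3Z)-7,9-bis(benzyloxy)-5-[(E)-2-iodoethenyl]-5-methyl-6-(2-methylpropyl)-5,6-dihydro-2H-1-benzoxocin-2-one | CC(C)C[C@H]1c2c(OCc3ccccc3)cc(OCc3ccccc3)cc2OC(=O)/C=C\[C@@]1(C)/C=C/I
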